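The readings are simulated for substances that don't exist, and the scatter is random.

I had 3 questions to answer, and the one quantity that served the first and the third was the catalyst charge that does no work.

| flask | starting material | reagent | free catalyst | time |
|---|---|---|---|---|
| larch | 0.100 M | 0.110 M | 0.00100 M |  |
| cedar | 0.0400 M | 0.0500 M | 0.00100 M |  |
| elm | 0.100 M | 0.110 M | 0.00150 M |  |
| alder | 0.100 M | 0.110 M | 0.00240 M | 18 min |

- larch run (time / min: [starting material] / M): 0.72: 0.0976; 1.4: 0.0950; 2.6: 0.0915; 5.0: 0.0832; 9.5: 0.0702; 18: 0.0496
- cedar run (time / min: [starting material] / M): 0.72: 0.0389; 1.4: 0.0378; 2.6: 0.0363; 5.0: 0.0320; 9.5: 0.0264; 18: 0.0168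
- elm run (time / min: [starting material] / M): 0.72: 0.0960; 1.4: 0.0921; 2.6: 0.0854; 5.0: 0.0732; 9.5: 0.0546; 18: 0.0296

(scatter of a reading: 3 × 10⁻⁴ M)

1. order of the initial rate in [free catalyst], near the charge of the larch run, the rate being that where two percent of its starting material are target
2. the cedar run starts with 0.0600 M less of starting material and of reagent than the larch run, and with no target. Compared where both hold the same amount of starting material, once fifteen percent of what the cedar run was charged with has turned into target, is the cedar run faster, slower or alike (within a tenth)?
3. starting material in the alder run at 18 min, as a share of the starting material charged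

- Overall: starting material + reagent -> target, with free catalyst as catalyst.
- Constant volume, constant temperature.
- A reading of a species includes what of it is bound.
- "The second partner" is reagent.
- An order is taken over about fifteen percent of the charge, up and down.

My reckoning, with starting material, charged at less than the reagent, as the limiting reagent:

1. The elm run reached the final larch reading, 0.0496 M, at 10.8 min. Its clock therefore ran 1.66 times the larch clock, on 1.50 times the catalyst.

2. I assumed that rate follows the charge minus a fixed amount. That gave 2.44 × 10⁻⁴ M, the dead charge: catalyst charged but doing no work, equal in each flask. The order near the larch charge is then charge over working charge, 1.32.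

3. At 0.0400 M of starting material, the larch path holds 0.0500 M of reagent, which is the cedar charge, so cedar can continue it. On the larch clock, elm's 13.8 min at that point becomes 23.0 min. From there to 0.0296 M, elm took 6.95 min of larch clock and cedar took 6.82 min. The ratio of 1.02 reads as alike.

4. The alder run's clock is 2.85 times the larch clock, so its 18 min buys 51.3 min.

5. The ledger of the alder charge, 0.100 M:
- The first 0.0600 M turned costs 23.0 min.
- The next 0.0232 M costs the cedar 18 min.
- That leaves 10.4 min to spend on the tail, whose time constant in the cedar run read 18.8 min.
- The tail turns 0.00713 M.
- The balance is 0.00967 M, or 9.67 % of the charge.

The forecast gave 1.3, alike and 9 %, the last a little below my figure. Its ground for the second answer was “Target therefore has little effect”.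

The flask gave 1.3, alike and 9.91 %.

    free catalyst + starting material → catalyst-substrate complex (189.0 M⁻¹ min⁻¹)
    catalyst-substrate complex + reagent → target + free catalyst (75.60 M⁻¹ min⁻¹)
    free catalyst + impurity → spent catalyst
    free catalyst + starting material ⇌ idle catalyst-substrate complex, settled at all times (6.900 M⁻¹)

The order above one came from the loss of free catalyst to the impurity: with that loss taken away, the order fell from 1.3 to 1.0. The dead charge carries this to the elm run. The larch run made target equal to a quarter of its charge at 7.77 min, and dividing by the working-charge ratio from the dead charge, 1.66, gives 4.68 min. The elm run reached that point at 4.71 min.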